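**Retrosynthetic overview**
- The two acetates are installed last. The C1′=C3 exocyclic alkene is cut by an aldol addition and dehydration between a C1′ aldehyde (C3′ silyl ether, C10′ benzoate) and a 4‑silyloxy‑5‑isobutenyl γ‑lactone.
- The strategy rests on C3′, the acetoxy‑bearing allylic stereocentre two carbons from C1′ (the alkylidene carbon on the lactone). C1′ and C3′ form a latent 1,3‑dioxygen pair, which is what remains when a C2′–C3′ oxirane carrying its hydroxyl on C1′ is opened by hydride at C2′.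
- The (2S,3S)‑epoxy alcohol comes from tartrate‑controlled, hydroxyl‑directed epoxidation of a (2E,4E,8Z)‑trienol. The trienol is built from nerol by etherification, allylic oxidation of the E methyl group, two‑carbon olefination and ester reduction.
- The lactone (C4 S, C5 R) comes from 2‑deoxy‑D‑ribose: oxidation closes the γ‑lactone, and the C5 hydroxymethyl becomes the isobutenyl group through the aldehyde and a Wittig reaction.
- Ring order: the γ‑lactone (step 13) is the only ring of the target; the oxirane (step 6) is transient and is opened in step 7.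

Key step: step 6

Remark on the chemistry: chain atoms are numbered C1′ (alkylidene carbon) to C10′ (benzoate carbon). The C10′ oxygen is carried as a 4‑methoxybenzyl ether, because a benzoate would not survive the two aluminium hydride steps and this ether can later be removed oxidatively beside the silyl ethers.

**Route**

Step 1
Reactants: 1 nerol
Product: 2 neryl 4‑methoxybenzyl ether
Conditions: NaH, 4‑methoxybenzyl chloride, nBu4NI (cat.), THF/DMF, 0 °C to rt
Reagents that add atoms: 4‑methoxybenzyl chloride, COc1ccc(CCl)cc1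
Why: Williamson etherification of the primary allylic alkoxide leaves the Z alkene untouched and gives an ether that tolerates hydride reagents and titanium alkoxides.

Step 2
Reactants: 2 neryl 4‑methoxybenzyl ether
Product: 3 (2E,6Z)-8-[(4-methoxybenzyl)oxy]-2,6-dimethylocta-2,6-dien-1-ol
Conditions: SeO2 (0.3 equiv), tBuOOH (3 equiv), salicylic acid (cat.), CH2Cl2, rt
Reagents that add atoms: tert‑butyl hydroperoxide, CC(C)(C)OO; selenium dioxide as oxygen carrier, O=[Se]=O
Why: SeO2‑catalysed allylic oxidation (ene reaction, then [2,3]‑sigmatropic shift) should hydroxylate the E methyl group of the electron‑rich terminal alkene, the C2 alkene being deactivated by the allylic ether; any enal formed converges in step 3.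

Step 3
Reactants: 3 (2E,6Z)-8-[(4-methoxybenzyl)oxy]-2,6-dimethylocta-2,6-dien-1-ol
Product: 4 (2E,6Z)-8-[(4-methoxybenzyl)oxy]-2,6-dimethylocta-2,6-dienal
Conditions: MnO2 (excess), CH2Cl2, rt
Reagents that add atoms: none
Why: MnO2 oxidises allylic alcohols chemoselectively to enals and should leave the ether, the isolated alkene and the E geometry intact.

Step 4
Reactants: 4 (2E,6Z)-8-[(4-methoxybenzyl)oxy]-2,6-dimethylocta-2,6-dienal; 5 triethyl phosphonoacetate
Product: 7 ethyl (2E,4E,8Z)-10-[(4-methoxybenzyl)oxy]-4,8-dimethyldeca-2,4,8-trienoate, via sodium phosphonate carbanion 6 (not isolated)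
Conditions: NaH, THF, 0 °C; then 4, 0 °C to rt
Reagents that add atoms: none
Why: Horner–Wadsworth–Emmons olefination with a stabilised phosphonate is expected to give the new C2=C3 alkene with E geometry.

Step 5
Reactants: 7 ethyl (2E,4E,8Z)-10-[(4-methoxybenzyl)oxy]-4,8-dimethyldeca-2,4,8-trienoate
Product: 8 (2E,4E,8Z)-10-[(4-methoxybenzyl)oxy]-4,8-dimethyldeca-2,4,8-trien-1-ol
Conditions: iBu2AlH (2.3 equiv), CH2Cl2, −78 °C; aq. KNaC4H4O6 work‑up
Reagents that add atoms: none
Why: 1,2‑reduction of the dienoate by iBu2AlH at low temperature should give the dienol without conjugate reduction or alkene isomerisation.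

Step 6
Reactants: 8 (2E,4E,8Z)-10-[(4-methoxybenzyl)oxy]-4,8-dimethyldeca-2,4,8-trien-1-ol
Product: 9 [(2S,3S)-3-[(2E,6Z)-8-[(4-methoxybenzyl)oxy]-6-methylocta-2,6-dien-2-yl]oxiran-2-yl]methanol
Conditions: Ti(OiPr)4 (10 mol%), L‑(+)‑diethyl tartrate (12 mol%), tBuOOH (2 equiv, anhydrous), 4 Å molecular sieves, CH2Cl2, −20 °C; non‑acidic work‑up
Reagents that add atoms: tert‑butyl hydroperoxide, CC(C)(C)OO
Why: Ti(OiPr)4 and the tartrate form a dimeric tetravalent titanium complex that exchanges isopropoxide for the C1 alkoxide of 8 and for tert‑butyl peroxide, and the peroxide oxygen is then transferred to the C2=C3 π bond in one concerted step that forms the C2–O and C3–O bonds together (Katsuki–Sharpless asymmetric epoxidation, known for 2,4‑dien‑1‑ols at the proximal alkene). The oxirane is closed by this concerted [2+1] oxygen‑atom addition and not by cyclisation of a chain, and the addition is syn‑stereospecific, so the E alkene gives the trans epoxide. Both new stereocentres, C2 and C3, are set by the tartrate: with the L‑(+)‑ester, oxygen is delivered to the face that gives (2S,3S) (alkene in the plane, CH2OH at the lower right, oxygen from below). Site selectivity for C2=C3 over C4=C5 and C8=C9 is needed and is secured by the C1 hydroxyl, the only group that binds titanium, and face selectivity is secured by the tartrate. Because the 3‑alkenyl epoxide can open at its allylic C3–O bond under acid, catalytic titanium, molecular sieves, low temperature and a non‑acidic work‑up are used.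

Step 7
Reactants: 9 [(2S,3S)-3-[(2E,6Z)-8-[(4-methoxybenzyl)oxy]-6-methylocta-2,6-dien-2-yl]oxiran-2-yl]methanol
Product: 10 (3R,4E,8Z)-10-[(4-methoxybenzyl)oxy]-4,8-dimethyldeca-4,8-diene-1,3-diol
Conditions: NaAlH2(OCH2CH2OMe)2, THF, −20 to 0 °C; aq. KNaC4H4O6 work‑up
Reagents that add atoms: none
Why: Regioselective reductive opening of a 2,3‑epoxy alcohol, in which the C1 aluminium alkoxide delivers hydride intramolecularly to C2, should give the 1,3‑diol; the C3–O bond is not touched, and the descriptor changes from S to R only because the CIP priorities change.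

Step 8
Reactants: 10 (3R,4E,8Z)-10-[(4-methoxybenzyl)oxy]-4,8-dimethyldeca-4,8-diene-1,3-diol
Product: 11 (3R,4E,8Z)-1,3-bis[(tert-butyldimethylsilyl)oxy]-10-[(4-methoxybenzyl)oxy]-4,8-dimethyldeca-4,8-diene
Conditions: tBuMe2SiOTf (2.5 equiv), 2,6‑lutidine, CH2Cl2, −78 to 0 °C
Reagents that add atoms: tert‑butyldimethylsilyl trifluoromethanesulfonate, CC(C)(C)[Si](C)(C)OS(=O)(=O)C(F)(F)F
Why: Silylation with the triflate and a hindered base protects both the primary and the hindered secondary allylic hydroxyl without ionising the allylic C3–O bond.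

Step 9
Reactants: 11 (3R,4E,8Z)-1,3-bis[(tert-butyldimethylsilyl)oxy]-10-[(4-methoxybenzyl)oxy]-4,8-dimethyldeca-4,8-diene
Product: 12 (2Z,6E,8R)-8,10-bis[(tert-butyldimethylsilyl)oxy]-3,7-dimethyldeca-2,6-dien-1-ol
Conditions: DDQ (1.2 equiv), CH2Cl2/pH 7 buffer, 0 °C
Reagents that add atoms: none
Why: Oxidative cleavage of the 4‑methoxybenzyl ether by DDQ (benzylic hydride abstraction, hydrolysis of the oxocarbenium ion) is orthogonal to both silyl ethers, and the cold buffered medium limits further oxidation of the freed allylic alcohol.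

Step 10
Reactants: 12 (2Z,6E,8R)-8,10-bis[(tert-butyldimethylsilyl)oxy]-3,7-dimethyldeca-2,6-dien-1-ol
Product: 13 (2Z,6E,8R)-8,10-bis[(tert-butyldimethylsilyl)oxy]-3,7-dimethyldeca-2,6-dien-1-yl benzoate
Conditions: BzCl, pyridine, DMAP (cat.), CH2Cl2, 0 °C
Reagents that add atoms: benzoyl chloride, O=C(Cl)c1ccccc1
Why: Acylation of the only free, primary allylic hydroxyl installs the benzoate of the target now that no hydride step remains.

Step 11
Reactants: 13 (2Z,6E,8R)-8,10-bis[(tert-butyldimethylsilyl)oxy]-3,7-dimethyldeca-2,6-dien-1-yl benzoate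
Product: 14 (2Z,6E,8R)-8-[(tert-butyldimethylsilyl)oxy]-10-hydroxy-3,7-dimethyldeca-2,6-dien-1-yl benzoate
Conditions: HF·pyridine, pyridine, THF, 0 °C
Reagents that add atoms: none
Why: Buffered HF·pyridine should cleave the unhindered primary silyl ether much faster than the secondary one flanked by the C7 methyl‑substituted alkene, and the benzoate is stable to it.

Step 12
Reactants: 14 (2Z,6E,8R)-8-[(tert-butyldimethylsilyl)oxy]-10-hydroxy-3,7-dimethyldeca-2,6-dien-1-yl benzoate
Product: 15 (2Z,6E,8R)-8-[(tert-butyldimethylsilyl)oxy]-3,7-dimethyl-10-oxodeca-2,6-dien-1-yl benzoate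
Conditions: Dess–Martin periodinane, CH2Cl2, 0 °C to rt; aq. NaHCO3/Na2S2O3 work‑up
Reagents that add atoms: none
Why: Dess–Martin oxidation under near‑neutral conditions gives the β‑silyloxy aldehyde without β‑elimination; it is used at once.

Step 13
Reactants: 16 2‑deoxy‑D‑ribose
Product: 17 (4S,5R)-4-hydroxy-5-(hydroxymethyl)oxolan-2-one
Conditions: Br2, H2O, rt; then concentration
Reagents that add atoms: none
Why: Bromine‑water oxidation of the aldose hemiacetal gives the aldonic acid, which settles as the five‑membered 1,4‑lactone; the sugar C3 and C4 centres are untouched and become C4 (S) and C5 (R) of the lactone, trans to each other.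

Step 14
Reactants: 17 (4S,5R)-4-hydroxy-5-(hydroxymethyl)oxolan-2-one
Product: 18 (4S,5R)-4-[(tert-butyldimethylsilyl)oxy]-5-{[(tert-butyldimethylsilyl)oxy]methyl}oxolan-2-one
Conditions: tBuMe2SiCl (2.5 equiv), imidazole, DMF, rt
Reagents that add atoms: tert‑butyldimethylsilyl chloride, CC(C)(C)[Si](C)(C)Cl
Why: Standard imidazole‑promoted silylation protects both hydroxyls without opening or epimerising the lactone.

Step 15
Reactants: 18 (4S,5R)-4-[(tert-butyldimethylsilyl)oxy]-5-{[(tert-butyldimethylsilyl)oxy]methyl}oxolan-2-one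
Product: 19 (4S,5R)-4-[(tert-butyldimethylsilyl)oxy]-5-(hydroxymethyl)oxolan-2-one
Conditions: CF3CO2H/H2O/THF (1:1:4), 0 °C
Reagents that add atoms: none
Why: Acid‑catalysed hydrolysis removes the less hindered primary silyl ether selectively, as established for 3,5‑bis‑silylated 2‑deoxyribose derivatives, and acid rules out silyl migration.

Step 16
Reactants: 19 (4S,5R)-4-[(tert-butyldimethylsilyl)oxy]-5-(hydroxymethyl)oxolan-2-one
Product: 20 (2S,3S)-3-[(tert-butyldimethylsilyl)oxy]-5-oxooxolane-2-carbaldehyde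
Conditions: Dess–Martin periodinane, CH2Cl2, 0 °C to rt; crude aldehyde used directly
Reagents that add atoms: none
Why: Neutral Dess–Martin oxidation should give the α‑alkoxy aldehyde without epimerisation at C2 or β‑elimination of the silyloxy group (the S descriptor at C2 reflects only the new CIP priority of the formyl group).

Step 17
Reactants: 20 (2S,3S)-3-[(tert-butyldimethylsilyl)oxy]-5-oxooxolane-2-carbaldehyde; 21 isopropyltriphenylphosphonium iodide
Product: 23 (4S,5R)-4-[(tert-butyldimethylsilyl)oxy]-5-(2-methylprop-1-en-1-yl)oxolan-2-one, via isopropylidene ylide 22 (not isolated)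
Conditions: 21, nBuLi, THF, 0 °C; then 20, −78 to 0 °C
Reagents that add atoms: none
Why: Wittig olefination with the non‑stabilised ylide should add to the aldehyde at −78 °C faster than it deprotonates the substrate or attacks the lactone carbonyl, and the symmetrical alkene terminus raises no geometry question.

Step 18
Reactants: 23 (4S,5R)-4-[(tert-butyldimethylsilyl)oxy]-5-(2-methylprop-1-en-1-yl)oxolan-2-one; 15 (2Z,6E,8R)-8-[(tert-butyldimethylsilyl)oxy]-3,7-dimethyl-10-oxodeca-2,6-dien-1-yl benzoate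
Product: 25 (2Z,6E,8R)-8-[(tert-butyldimethylsilyl)oxy]-10-[(3S,4S,5R)-4-[(tert-butyldimethylsilyl)oxy]-5-(2-methylprop-1-en-1-yl)-2-oxooxolan-3-yl]-10-hydroxy-3,7-dimethyldeca-2,6-dien-1-yl benzoate (C10 epimers), via lithium enolate 24 (not isolated)
Conditions: LiN(SiMe3)2 (1.05 equiv), THF, −78 °C; then 15, −78 °C; AcOH quench
Reagents that add atoms: none
Why: Aldol addition of the lactone lithium enolate, which at −78 °C does not expel the poor silanolate leaving group, should occur at the aldehyde only (the benzoate is inert) and anti to the C4 silyloxy group; the C3 and C10 configurations are erased in step 19.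

Step 19
Reactants: 25 aldol adduct (C10 epimers)
Product: 27 (2Z,6E,8R,10E)-8-[(tert-butyldimethylsilyl)oxy]-10-[(4S,5R)-4-[(tert-butyldimethylsilyl)oxy]-5-(2-methylprop-1-en-1-yl)-2-oxooxolan-3-ylidene]-3,7-dimethyldeca-2,6-dien-1-yl benzoate, via C10 mesylate 26 (not isolated)
Conditions: MsCl, Et3N, CH2Cl2, 0 °C; then DBU, 0 °C to rt
Reagents that add atoms: none
Why: Mesylation followed by E1cB elimination through the lactone enolate expels the mesylate, a far better leaving group than either silyloxy group, and is expected to favour the E alkylidene lactone with the chain anti to the carbonyl, both aldol epimers converging.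

Step 20
Reactants: 27 bis‑silyl E‑alkylidene lactone
Product: 28 (2Z,6E,8R,10E)-8-hydroxy-10-[(4S,5R)-4-hydroxy-5-(2-methylprop-1-en-1-yl)-2-oxooxolan-3-ylidene]-3,7-dimethyldeca-2,6-dien-1-yl benzoate
Conditions: HF·pyridine (excess), pyridine, THF, 0 °C to rt
Reagents that add atoms: none
Why: Fluoride‑driven cleavage of both secondary silyl ethers under weakly acidic, non‑basic conditions spares the benzoate, the lactone and the alkene geometry; the E alkene keeps C8–OH from reaching the lactone carbonyl, so translactonisation is not possible.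

Step 21
Reactants: 28 diol
Product: 29 (2Z,6E,8R,10E)-8-acetoxy-10-[(4S,5R)-4-acetoxy-5-(2-methylprop-1-en-1-yl)-2-oxooxolan-3-ylidene]-3,7-dimethyldeca-2,6-dien-1-yl benzoate
Conditions: Ac2O, pyridine, DMAP (cat.), CH2Cl2, 0 °C to rt
Reagents that add atoms: acetic anhydride, CC(=O)OC(C)=O
Why: Acylation of both secondary hydroxyls under mild amine catalysis touches no stereocentre and avoids the strong base that could trigger vinylogous elimination of the C8 acetate.

**Compound list**
1 | nerol, (2Z)-3,7-dimethylocta-2,6-dien-1-ol | CC(C)=CCC/C(C)=C\CO | starting material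
2 | 1-({[(2Z)-3,7-dimethylocta-2,6-dien-1-yl]oxy}methyl)-4-methoxybenzene | CC(C)=CCC/C(C)=C\COCc1ccc(OC)cc1 | intermediate
3 | (2E,6Z)-8-[(4-methoxybenzyl)oxy]-2,6-dimethylocta-2,6-dien-1-ol | OC/C(C)=C/CC/C(C)=C\COCc1ccc(OC)cc1 | intermediate
4 | (2E,6Z)-8-[(4-methoxybenzyl)oxy]-2,6-dimethylocta-2,6-dienal | O=C/C(C)=C/CC/C(C)=C\COCc1ccc(OC)cc1 | intermediate
5 | triethyl phosphonoacetate | CCOC(=O)CP(=O)(OCC)OCC | starting material
6 | sodium salt of the carbanion of 5 | [Na+].CCOC(=O)[CH-]P(=O)(OCC)OCC | intermediate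
7 | ethyl (2E,4E,8Z)-10-[(4-methoxybenzyl)oxy]-4,8-dimethyldeca-2,4,8-trienoate | CCOC(=O)/C=C/C(C)=C/CC/C(C)=C\COCc1ccc(OC)cc1 | intermediate
8 | (2E,4E,8Z)-10-[(4-methoxybenzyl)oxy]-4,8-dimethyldeca-2,4,8-trien-1-ol | OC/C=C/C(C)=C/CC/C(C)=C\COCc1ccc(OC)cc1 | intermediate
9 | [(2S,3S)-3-[(2E,6Z)-8-[(4-methoxybenzyl)oxy]-6-methylocta-2,6-dien-2-yl]oxiran-2-yl]methanol | OC[C@@H]1O[C@H]1/C(C)=C/CC/C(C)=C\COCc1ccc(OC)cc1 | intermediate
10 | (3R,4E,8Z)-10-[(4-methoxybenzyl)oxy]-4,8-dimethyldeca-4,8-diene-1,3-diol | OCC[C@@H](O)/C(C)=C/CC/C(C)=C\COCc1ccc(OC)cc1 | intermediate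
11 | (3R,4E,8Z)-1,3-bis[(tert-butyldimethylsilyl)oxy]-10-[(4-methoxybenzyl)oxy]-4,8-dimethyldeca-4,8-diene | CC(C)(C)[Si](C)(C)OCC[C@@H](O[Si](C)(C)C(C)(C)C)/C(C)=C/CC/C(C)=C\COCc1ccc(OC)cc1 | intermediate
12 | (2Z,6E,8R)-8,10-bis[(tert-butyldimethylsilyl)oxy]-3,7-dimethyldeca-2,6-dien-1-ol | CC(C)(C)[Si](C)(C)OCC[C@@H](O[Si](C)(C)C(C)(C)C)/C(C)=C/CC/C(C)=C\CO | intermediate
13 | (2Z,6E,8R)-8,10-bis[(tert-butyldimethylsilyl)oxy]-3,7-dimethyldeca-2,6-dien-1-yl benzoate | CC(C)(C)[Si](C)(C)OCC[C@@H](O[Si](C)(C)C(C)(C)C)/C(C)=C/CC/C(C)=C\COC(=O)c1ccccc1 | intermediate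
14 | (2Z,6E,8R)-8-[(tert-butyldimethylsilyl)oxy]-10-hydroxy-3,7-dimethyldeca-2,6-dien-1-yl benzoate | OCC[C@@H](O[Si](C)(C)C(C)(C)C)/C(C)=C/CC/C(C)=C\COC(=O)c1ccccc1 | intermediate
15 | (2Z,6E,8R)-8-[(tert-butyldimethylsilyl)oxy]-3,7-dimethyl-10-oxodeca-2,6-dien-1-yl benzoate | O=CC[C@@H](O[Si](C)(C)C(C)(C)C)/C(C)=C/CC/C(C)=C\COC(=O)c1ccccc1 | intermediate
16 | 2-deoxy-D-ribose | O=CC[C@H](O)[C@H](O)CO | starting material
17 | (4S,5R)-4-hydroxy-5-(hydroxymethyl)oxolan-2-one | O=C1C[C@H](O)[C@@H](CO)O1 | intermediate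
18 | (4S,5R)-4-[(tert-butyldimethylsilyl)oxy]-5-{[(tert-butyldimethylsilyl)oxy]methyl}oxolan-2-one | O=C1C[C@H](O[Si](C)(C)C(C)(C)C)[C@@H](CO[Si](C)(C)C(C)(C)C)O1 | intermediate
19 | (4S,5R)-4-[(tert-butyldimethylsilyl)oxy]-5-(hydroxymethyl)oxolan-2-one | O=C1C[C@H](O[Si](C)(C)C(C)(C)C)[C@@H](CO)O1 | intermediate
20 | (2S,3S)-3-[(tert-butyldimethylsilyl)oxy]-5-oxooxolane-2-carbaldehyde | O=C1C[C@H](O[Si](C)(C)C(C)(C)C)[C@@H](C=O)O1 | intermediate
21 | isopropyltriphenylphosphonium iodide | CC(C)[P+](c1ccccc1)(c1ccccc1)c1ccccc1.[I-] | starting material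
22 | isopropylidenetriphenylphosphorane | CC(C)=P(c1ccccc1)(c1ccccc1)c1ccccc1 | intermediate
23 | (4S,5R)-4-[(tert-butyldimethylsilyl)oxy]-5-(2-methylprop-1-en-1-yl)oxolan-2-one | O=C1C[C@H](O[Si](C)(C)C(C)(C)C)[C@@H](C=C(C)C)O1 | intermediate
24 | lithium enolate of 23 | [Li+].[O-]C1=C[C@H](O[Si](C)(C)C(C)(C)C)[C@@H](C=C(C)C)O1 | intermediate
25 | (2Z,6E,8R)-8-[(tert-butyldimethylsilyl)oxy]-10-[(3S,4S,5R)-4-[(tert-butyldimethylsilyl)oxy]-5-(2-methylprop-1-en-1-yl)-2-oxooxolan-3-yl]-10-hydroxy-3,7-dimethyldeca-2,6-dien-1-yl benzoate, C10 epimers | O=C1[C@@H](C(O)C[C@@H](O[Si](C)(C)C(C)(C)C)/C(C)=C/CC/C(C)=C\COC(=O)c2ccccc2)[C@H](O[Si](C)(C)C(C)(C)C)[C@@H](C=C(C)C)O1 | intermediate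
26 | (2Z,6E,8R)-8-[(tert-butyldimethylsilyl)oxy]-10-[(3R,4S,5R)-4-[(tert-butyldimethylsilyl)oxy]-5-(2-methylprop-1-en-1-yl)-2-oxooxolan-3-yl]-10-(methanesulfonyloxy)-3,7-dimethyldeca-2,6-dien-1-yl benzoate, C10 epimers (same spatial arrangement at C3 as 25) | O=C1[C@@H](C(OS(C)(=O)=O)C[C@@H](O[Si](C)(C)C(C)(C)C)/C(C)=C/CC/C(C)=C\COC(=O)c2ccccc2)[C@H](O[Si](C)(C)C(C)(C)C)[C@@H](C=C(C)C)O1 | intermediate
27 | (2Z,6E,8R,10E)-8-[(tert-butyldimethylsilyl)oxy]-10-[(4S,5R)-4-[(tert-butyldimethylsilyl)oxy]-5-(2-methylprop-1-en-1-yl)-2-oxooxolan-3-ylidene]-3,7-dimethyldeca-2,6-dien-1-yl benzoate | CC(C)(C)[Si](C)(C)O[C@H](C/C=C1/C(=O)O[C@H](C=C(C)C)[C@H]1O[Si](C)(C)C(C)(C)C)/C(C)=C/CC/C(C)=C\COC(=O)c1ccccc1 | intermediate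
28 | (2Z,6E,8R,10E)-8-hydroxy-10-[(4S,5R)-4-hydroxy-5-(2-methylprop-1-en-1-yl)-2-oxooxolan-3-ylidene]-3,7-dimethyldeca-2,6-dien-1-yl benzoate | O[C@H](C/C=C1/C(=O)O[C@H](C=C(C)C)[C@H]1O)/C(C)=C/CC/C(C)=C\COC(=O)c1ccccc1 | intermediate
29 | (2Z,6E,8R,10E)-8-acetoxy-10-[(4S,5R)-4-acetoxy-5-(2-methylprop-1-en-1-yl)-2-oxooxolan-3-ylidene]-3,7-dimethyldeca-2,6-dien-1-yl benzoate | CC(=O)O[C@H](C/C=C1/C(=O)O[C@H](C=C(C)C)[C@H]1OC(C)=O)/C(C)=C/CC/C(C)=C\COC(=O)c1ccccc1 | target

**Step count**
Total steps: 21. Longest linear sequence: 16 (steps 1–12, then 18–21); the lactone branch (steps 13–17) joins at step 18.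

**Steps most likely to fail**

1. Step 7. Hydride may be delivered to the allylic C3 or in conjugate fashion through the C4=C5 alkene instead of to C2, which would erode the regiocontrol that places the oxygen on C3′. The fallback sets out from 9 and comes back at 10. Epoxy alcohol 9 is oxidised with TEMPO/PhI(OAc)2 in MeCN–water to the glycidic acid (2R,3S)-3-[(2E,6Z)-8-[(4-methoxybenzyl)oxy]-6-methylocta-2,6-dien-2-yl]oxirane-2-carboxylic acid F1. This is esterified with Me3SiCHN2 to methyl (2R,3S)-3-[(2E,6Z)-8-[(4-methoxybenzyl)oxy]-6-methylocta-2,6-dien-2-yl]oxirane-2-carboxylate F2. Electron transfer from SmI2 (divalent samarium; THF, HMPA, Me2NCH2CH2OH, −78 °C) to the ester carbonyl cleaves only the adjacent C2–O bond, giving methyl (3R,4E,8Z)-3-hydroxy-10-[(4-methoxybenzyl)oxy]-4,8-dimethyldeca-4,8-dienoate F3. LiBH4 then reduces the ester to diol 10. The regiochemistry is then fixed by the position of the carbonyl and not by a hydride trajectory.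

2. Step 17. The basic ylide may deprotonate the aldehyde at C2 or the lactone α‑position, leading to epimerisation or β‑elimination of the silyloxy group before olefination. The fallback sets out from 20 and comes back at 23. Aldehyde 20 is methylenated under non‑basic conditions with Zn/CH2Br2/TiCl4 in THF/CH2Cl2 to (4S,5R)-4-[(tert-butyldimethylsilyl)oxy]-5-ethenyloxolan-2-one F4. Cross‑metathesis of the vinyl group with excess 2‑methylbut‑2‑ene, using the second‑generation Grubbs catalyst (H2IMes)(PCy3)Cl2Ru=CHPh in CH2Cl2 at 40 °C, then gives the isobutenyl lactone 23.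

3. Step 19. The E1cB elimination may show poor geometric control (formation of the Z alkylidene lactone) or continue to a vinylogous elimination of the C8 silyloxy group on long exposure to DBU. The fallback sets out from 23 and comes back at 27, replacing steps 18 and 19. The enolate of 23 (LiN(iPr)2, THF, −78 °C) is O‑phosphorylated with ClP(O)(OEt)2, and a second equivalent of LiN(iPr)2 induces the 1,3‑shift of phosphorus from oxygen to carbon. This gives diethyl [(4R,5R)-4-[(tert-butyldimethylsilyl)oxy]-5-(2-methylprop-1-en-1-yl)-2-oxooxolan-3-yl]phosphonate F5 as C3 epimers; the C4 descriptor changes only through CIP priority. Its sodium salt (NaH, THF, 0 °C) condenses with aldehyde 15 in a Horner–Wadsworth–Emmons reaction to give 27 directly, without a mesylate or amidine base.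

**Further compounds**
F1 | step 7 | (2R,3S)-3-[(2E,6Z)-8-[(4-methoxybenzyl)oxy]-6-methylocta-2,6-dien-2-yl]oxirane-2-carboxylic acid | OC(=O)[C@@H]1O[C@H]1/C(C)=C/CC/C(C)=C\COCc1ccc(OC)cc1
F2 | step 7 | methyl (2R,3S)-3-[(2E,6Z)-8-[(4-methoxybenzyl)oxy]-6-methylocta-2,6-dien-2-yl]oxirane-2-carboxylate | COC(=O)[C@@H]1O[C@H]1/C(C)=C/CC/C(C)=C\COCc1ccc(OC)cc1
F3 | step 7 | methyl (3R,4E,8Z)-3-hydroxy-10-[(4-methoxybenzyl)oxy]-4,8-dimethyldeca-4,8-dienoate | COC(=O)C[C@@H](O)/C(C)=C/CC/C(C)=C\COCc1ccc(OC)cc1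
F4 | step 17 | (4S,5R)-4-[(tert-butyldimethylsilyl)oxy]-5-ethenyloxolan-2-one | O=C1C[C@H](O[Si](C)(C)C(C)(C)C)[C@@H](C=C)O1
F5 | step 19 | diethyl [(4R,5R)-4-[(tert-butyldimethylsilyl)oxy]-5-(2-methylprop-1-en-1-yl)-2-oxooxolan-3-yl]phosphonate, C3 epimers | O=C1C(P(=O)(OCC)OCC)[C@H](O[Si](C)(C)C(C)(C)C)[C@@H](C=C(C)C)O1
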